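**Retrosynthetic overview**

1. (Prostanoid numbering: C1 = carboxyl carbon, ring = C8–C12, lower chain = C13–C20.) 19 ⇐ methyl ester 18 ⇐ alkyne 16: the C6 ketone is carried as the C5≡C6 triple bond and unveiled last by a hydration steered by the C9 hydroxyl.
2. 16 ⇐ cyclopentenone 13 (C11–OH by conjugate borylation/oxidation, C9–OH by hydride reduction) ⇐ ring nitroalkene 12 (aerobic Nef reaction) ⇐ nitro alcohol 10 (C15 reduction, dehydration).
3. Key disconnection of 10: ring bonds C8–C12 and C9–C10 plus C13=C14, made in one flask from three achiral components, succinaldehyde 2 (C10–C13), nitroalkene 6 (C1–C9) and phosphonate 7 (C14–C20), by an amine-catalysed Michael/Henry domino and a Horner–Wadsworth–Emmons olefination.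
4. Enabling feature: in the cyclopentane ring C12 is α to C13 (a formyl carbon before it becomes the C13=C14 alkene) and C10 lies 1,4 to C13, so C10–C13 is a succinaldehyde unit (enamine donor at C12, acceptor at C10); the oxygen-bearing C9 and its neighbour C8 map onto the nitro carbon and β-carbon of a nitroalkene. The nitro group at C9 and the hydroxyl at C10 are temporary and are traded for the C9/C11 diol.
5. Rings: the cyclopentane (the only ring of the target) is closed in step 4; a temporary oxolane ring (O–C9–C8–C7–C6) is closed and reopened within step 10.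

Key step: step 4

Remark: the target is taken in the open 6-keto form as drawn; in solution it equilibrates with its 6,9-hemiketal, which does not affect the route.

**Route**

Step 1
Reactants: 1 2,5-dimethoxytetrahydrofuran
Product: 2 succinaldehyde
Conditions: H2O, 90 °C; MeOH distilled off, product distilled under reduced pressure and used fresh
Reagents that add atoms: water, O
Why: Acetal hydrolysis of the cyclic bis-acetal, driven by removal of methanol; fresh distillation limits oligomerization of the dialdehyde.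

Step 2
Reactants: 3 methyl hex-5-ynoate; 4 allyl bromide
Product: 5 methyl non-8-en-5-ynoate
Conditions: CuI (10 mol %), n-Bu4NI (10 mol %), K2CO3, DMF, rt
Reagents that add atoms: none
Why: Copper-catalysed coupling of a terminal alkyne with an allylic halide (copper acetylide allylation) should give the skipped enyne; the methyl ester tolerates the carbonate base.

Step 3
Reactants: 5 methyl non-8-en-5-ynoate
Product: 6 methyl (8E)-9-nitronon-8-en-5-ynoate
Conditions: AgNO2 (3 equiv), TEMPO (0.4 equiv), 4 Å MS, (CH2Cl)2, 70 °C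
Reagents that add atoms: silver nitrite, [Ag+].[O-]N=O
Why: Radical nitration of a terminal alkene: NO2 radical adds to the CH2 terminus and TEMPO-mediated loss of hydrogen from the nitro-bearing carbon should give the conjugated E-nitroalkene, the internal alkyne being far less reactive toward NO2 radical.

Step 4
Reactants: 2 succinaldehyde; 6 methyl (8E)-9-nitronon-8-en-5-ynoate; 7 dimethyl (2-oxoheptyl)phosphonate
Product: 10 methyl 7-[(1R,2S,3S,5R)-3-hydroxy-2-nitro-5-[(1E)-3-oxooct-1-en-1-yl]cyclopentyl]hept-5-ynoate, via Michael adduct 8 (not isolated), via nitrocyclopentanol aldehyde 9 (not isolated)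
Conditions: (S)-α,α-diphenylprolinol trimethylsilyl ether (10 mol %), 4-nitrophenol (10 mol %), MeCN, rt; then i-Pr2NEt, 0 °C to rt; then 7, LiCl, i-Pr2NEt, 0 °C to rt (one pot)
Reagents that add atoms: none
Why: The amine condenses with one formyl group of 2 to an E-enamine with one face shielded by the diphenyl(silyloxy)methyl group, and this enamine adds through an acyclic synclinal transition state to C8 of nitroalkene 6 (C8–C12 bond, enamine-mediated Michael addition); i-Pr2NEt then forms the nitronate, whose carbon C9 attacks the second formyl carbon C10 (C9–C10 bond, intramolecular Henry reaction), and the Masamune–Roush Horner–Wadsworth–Emmons reaction of the remaining formyl group with 7 gives the enone. The closest known reaction type is the diarylprolinol-silyl-ether-catalysed Michael/Henry domino of dialdehydes with nitroalkenes, followed by olefination in the same flask. The cyclopentane is closed in the 5-exo-trig mode (nitronate carbon onto the exocyclic C=O). C8 is set by the catalyst (the S catalyst should give 8R, as in additions of aldehydes to nitroalkenes in general) and cannot epimerize; C12 (α to formyl) and C9 (α to nitro) equilibrate under the amine base to the all-trans ring, so C12 ends trans to C8, and C10 follows from the reversible nitro-aldol; C9 and C10 are erased in steps 6 and 7 and need no control. The step needs cross-selectivity (enamine plus nitroalkene, not self-aldol of 2), which the much higher electrophilicity of the nitroalkene and the acid co-catalyst should secure, and the skipped nitro-enyne must not isomerize, which the weakly acidic Michael stage should secure because base is added only after 6 is consumed. The E geometry of C13=C14 follows from the stabilized phosphonate anion.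

Step 5
Reactants: 10 methyl 7-[(1R,2S,3S,5R)-3-hydroxy-2-nitro-5-[(1E)-3-oxooct-1-en-1-yl]cyclopentyl]hept-5-ynoate
Product: 11 methyl 7-[(1R,2S,3S,5R)-3-hydroxy-5-[(1E,3S)-3-hydroxyoct-1-en-1-yl]-2-nitrocyclopentyl]hept-5-ynoate
Conditions: (−)-Ipc2BCl [(−)-B-chlorodiisopinocampheylborane, 3 equiv], THF, −40 to −20 °C; then CH3CHO, 0 °C; aq. NaHCO3
Reagents that add atoms: none
Why: Reagent-controlled asymmetric reduction of the enone carbonyl by the chiral chloroborane (hydride transfer through a six-membered transition state, the alkenyl group acting as the large substituent) should give the 15S allylic alcohol; nitro, ester and alkyne are inert and the free ring hydroxyl only consumes reagent.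

Step 6
Reactants: 11 methyl 7-[(1R,2S,3S,5R)-3-hydroxy-5-[(1E,3S)-3-hydroxyoct-1-en-1-yl]-2-nitrocyclopentyl]hept-5-ynoate
Product: 12 methyl 7-[(1R,5R)-5-[(1E,3S)-3-hydroxyoct-1-en-1-yl]-2-nitrocyclopent-2-en-1-yl]hept-5-ynoate
Conditions: acidic Al2O3, (CH2Cl)2, 60 °C
Reagents that add atoms: none
Why: Surface-mediated dehydration of the β-nitro alcohol across C9–C10 should give the conjugated ring nitroalkene and erase the two uncontrolled centres C9 and C10, while the allylic C15 alcohol stays in place.

Step 7
Reactants: 12 methyl 7-[(1R,5R)-5-[(1E,3S)-3-hydroxyoct-1-en-1-yl]-2-nitrocyclopent-2-en-1-yl]hept-5-ynoate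
Product: 13 methyl 7-[(1R,2S)-2-[(1E,3S)-3-hydroxyoct-1-en-1-yl]-5-oxocyclopent-3-en-1-yl]hept-5-ynoate
Conditions: DABCO (2 equiv), O2 (1 atm), MeCN, 0 °C to rt
Reagents that add atoms: dioxygen, O=O
Why: Base-mediated aerobic Nef reaction: DABCO removes a C11 proton to give the allylic nitronate, whose C9 is oxygenated by O2 with loss of nitrite, so the C9 ketone should appear with the double bond transposed to C10=C11; the mild amine base should leave C8 and C12 untouched.

Step 8
Reactants: 13 methyl 7-[(1R,2S)-2-[(1E,3S)-3-hydroxyoct-1-en-1-yl]-5-oxocyclopent-3-en-1-yl]hept-5-ynoate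
Product: 15 methyl 7-[(1R,2R,3R)-3-hydroxy-2-[(1E,3S)-3-hydroxyoct-1-en-1-yl]-5-oxocyclopentyl]hept-5-ynoate, via boryl ketone 14 (not isolated)
Conditions: CuCl (5 mol %), Xantphos (5 mol %), NaOt-Bu (10 mol %), B2pin2 (1.1 equiv), MeOH (2 equiv), THF, 0 °C; then NaBO3·4H2O, THF/H2O, rt
Reagents that add atoms: bis(pinacolato)diboron, CC1(C)OB(OC1(C)C)B1OC(C)(C)C(C)(C)O1 (boryl group of 14 only); sodium perborate, [Na+].[O-]OB=O
Why: Copper-catalysed conjugate borylation of the cyclopentenone followed by oxidation of the C–B bond with retention; the boryl copper species should add to C11 on the face anti to the neighbouring C12 side chain, which sets the 11α (11R) hydroxyl.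

Step 9
Reactants: 15 methyl 7-[(1R,2R,3R)-3-hydroxy-2-[(1E,3S)-3-hydroxyoct-1-en-1-yl]-5-oxocyclopentyl]hept-5-ynoate
Product: 16 methyl 7-[(1R,2R,3R,5S)-3,5-dihydroxy-2-[(1E,3S)-3-hydroxyoct-1-en-1-yl]cyclopentyl]hept-5-ynoate
Conditions: LiBH(s-Bu)3 (L-Selectride, 3.5 equiv), THF, −78 °C; then H2O
Reagents that add atoms: none
Why: Substrate-controlled ketone reduction by a bulky trialkylborohydride, which should attack C9 on the face anti to the adjacent C8 chain and give the 9α (9S) alcohol, cis to the 11α hydroxyl; ester and alkyne are inert at −78 °C.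

Step 10
Reactants: 16 methyl 7-[(1R,2R,3R,5S)-3,5-dihydroxy-2-[(1E,3S)-3-hydroxyoct-1-en-1-yl]cyclopentyl]hept-5-ynoate
Product: 18 methyl 7-[(1R,2R,3R,5S)-3,5-dihydroxy-2-[(1E,3S)-3-hydroxyoct-1-en-1-yl]cyclopentyl]-6-oxoheptanoate, via enol ether 17 (not isolated)
Conditions: PdCl2(MeCN)2 (5 mol %), MeCN/H2O (10:1), rt; then pH 4 acetate buffer
Reagents that add atoms: water, O
Why: Divalent-palladium-catalysed alkyne hydration with participation of a neighbouring hydroxyl: the C9 hydroxyl, cis to the C8 chain, should attack C6 in the 5-exo-dig mode to give the bicyclic Z-enol ether, and hydrolysis of this enol ether places the ketone at C6 only.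

Step 11
Reactants: 18 methyl 7-[(1R,2R,3R,5S)-3,5-dihydroxy-2-[(1E,3S)-3-hydroxyoct-1-en-1-yl]cyclopentyl]-6-oxoheptanoate
Product: 19 7-[(1R,2R,3R,5S)-3,5-dihydroxy-2-[(1E,3S)-3-hydroxyoct-1-en-1-yl]cyclopentyl]-6-oxoheptanoic acid (6-keto-prostaglandin F1alpha)
Conditions: LiOH, THF/H2O, 0 °C to rt; then aq. HCl to pH 4
Reagents that add atoms: lithium hydroxide, [Li+].[OH-]
Why: Saponification of the methyl ester; the γ-hydroxy ketone has no base-labile stereocentre (C8 is β to the C6 carbonyl) and the acid is freed at mild pH.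

**Compound list**

1 | 2,5-dimethoxytetrahydrofuran (commercial cis/trans mixture) | COC1CCC(OC)O1 | starting material
2 | succinaldehyde (butanedial) | O=CCCC=O | intermediate
3 | methyl hex-5-ynoate | C#CCCCC(=O)OC | starting material
4 | allyl bromide (3-bromoprop-1-ene) | C=CCBr | starting material
5 | methyl non-8-en-5-ynoate | C=CCC#CCCCC(=O)OC | intermediate
6 | methyl (8E)-9-nitronon-8-en-5-ynoate | [O-][N+](=O)/C=C/CC#CCCCC(=O)OC | intermediate
7 | dimethyl (2-oxoheptyl)phosphonate | CCCCCC(=O)CP(=O)(OC)OC | starting material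
8 | methyl (8R,9R)-9-formyl-8-(nitromethyl)-11-oxoundec-5-ynoate (syn Michael adduct) | O=CC[C@@H](C=O)[C@H](C[N+](=O)[O-])CC#CCCCC(=O)OC | intermediate
9 | methyl 7-[(1R,2S,3S,5S)-5-formyl-3-hydroxy-2-nitrocyclopentyl]hept-5-ynoate (all-trans isomer expected as major) | O=C[C@@H]1[C@@H](CC#CCCCC(=O)OC)[C@H]([N+](=O)[O-])[C@@H](O)C1 | intermediate
10 | methyl 7-[(1R,2S,3S,5R)-3-hydroxy-2-nitro-5-[(1E)-3-oxooct-1-en-1-yl]cyclopentyl]hept-5-ynoate | CCCCCC(=O)/C=C/[C@@H]1[C@@H](CC#CCCCC(=O)OC)[C@H]([N+](=O)[O-])[C@@H](O)C1 | intermediate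
11 | methyl 7-[(1R,2S,3S,5R)-3-hydroxy-5-[(1E,3S)-3-hydroxyoct-1-en-1-yl]-2-nitrocyclopentyl]hept-5-ynoate | CCCCC[C@H](O)/C=C/[C@@H]1[C@@H](CC#CCCCC(=O)OC)[C@H]([N+](=O)[O-])[C@@H](O)C1 | intermediate
12 | methyl 7-[(1R,5R)-5-[(1E,3S)-3-hydroxyoct-1-en-1-yl]-2-nitrocyclopent-2-en-1-yl]hept-5-ynoate | CCCCC[C@H](O)/C=C/[C@@H]1[C@@H](CC#CCCCC(=O)OC)C([N+](=O)[O-])=CC1 | intermediate
13 | methyl 7-[(1R,2S)-2-[(1E,3S)-3-hydroxyoct-1-en-1-yl]-5-oxocyclopent-3-en-1-yl]hept-5-ynoate | CCCCC[C@H](O)/C=C/[C@@H]1[C@@H](CC#CCCCC(=O)OC)C(=O)C=C1 | intermediate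
14 | methyl 7-[(1R,2R,3R)-2-[(1E,3S)-3-hydroxyoct-1-en-1-yl]-5-oxo-3-(4,4,5,5-tetramethyl-1,3,2-dioxaborolan-2-yl)cyclopentyl]hept-5-ynoate | CCCCC[C@H](O)/C=C/[C@@H]1[C@@H](CC#CCCCC(=O)OC)C(=O)C[C@H]1B2OC(C)(C)C(C)(C)O2 | intermediate
15 | methyl 7-[(1R,2R,3R)-3-hydroxy-2-[(1E,3S)-3-hydroxyoct-1-en-1-yl]-5-oxocyclopentyl]hept-5-ynoate | CCCCC[C@H](O)/C=C/[C@@H]1[C@@H](CC#CCCCC(=O)OC)C(=O)C[C@H]1O | intermediate
16 | methyl 7-[(1R,2R,3R,5S)-3,5-dihydroxy-2-[(1E,3S)-3-hydroxyoct-1-en-1-yl]cyclopentyl]hept-5-ynoate | CCCCC[C@H](O)/C=C/[C@@H]1[C@@H](CC#CCCCC(=O)OC)[C@@H](O)C[C@H]1O | intermediate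
17 | methyl (5Z)-5-[(3aR,4R,5R,6aS)-5-hydroxy-4-[(1E,3S)-3-hydroxyoct-1-en-1-yl]hexahydro-2H-cyclopenta[b]furan-2-ylidene]pentanoate | CCCCC[C@H](O)/C=C/[C@@H]1[C@H]2C/C(=C/CCCC(=O)OC)O[C@H]2C[C@H]1O | intermediate
18 | methyl 7-[(1R,2R,3R,5S)-3,5-dihydroxy-2-[(1E,3S)-3-hydroxyoct-1-en-1-yl]cyclopentyl]-6-oxoheptanoate | CCCCC[C@H](O)/C=C/[C@@H]1[C@@H](CC(=O)CCCCC(=O)OC)[C@@H](O)C[C@H]1O | intermediate
19 | 7-[(1R,2R,3R,5S)-3,5-dihydroxy-2-[(1E,3S)-3-hydroxyoct-1-en-1-yl]cyclopentyl]-6-oxoheptanoic acid (6-keto-prostaglandin F1alpha) | CCCCC[C@H](O)/C=C/[C@@H]1[C@@H](CC(=O)CCCCC(=O)O)[C@@H](O)C[C@H]1O | target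

**Step count and risks**

Total step count: 11. Longest linear sequence: 10 steps (3 to 19, steps 2–11).

Steps most likely to fail:

1. Step 4. The donor may be lost to amine-catalysed self-aldolization and oligomerization of succinaldehyde, its excess may interfere with the telescoped olefination, and the three events may not stay clean in one flask. The fallback replaces the three-component domino by a stepwise sequence with a differentiated C4 dialdehyde. It sets out from 6: the same amine catalyst would add purchased 4,4-dimethoxybutanal F1 to 6 to give the acetal Michael adduct methyl (8R,9R)-9-formyl-11,11-dimethoxy-8-(nitromethyl)undec-5-ynoate F2, which is isolated. Aqueous CF3CO2H then frees the second formyl group, and the route is rejoined at 8. The Henry cyclization/epimerization to 9 (i-Pr2NEt, MeCN) and the olefination with 7 to 10 are then run as separate operations.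

2. Step 3. The radical nitration may be unselective, through NO2 radical attack on the alkyne or hydrogen abstraction at the doubly activated C7 methylene. The fallback is an ionic route that sets out from 5: ozonolysis of the terminal alkene (O3, CH2Cl2, −78 °C; Me2S) would give methyl 8-oxooct-5-ynoate F3, used crude and cold. A Henry reaction in nitromethane with a catalytic amine base at 0 °C would give racemic methyl 8-hydroxy-9-nitronon-5-ynoate F4, and dehydration with MsCl/Et3N (CH2Cl2, 0 °C) rejoins the route at 6.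

3. Step 8. The boryl copper species may protoborate the internal alkyne, or the alkoxide may cause double-bond migration or C8 epimerization of the cyclopentenone. The fallback sets out from 13: nucleophilic epoxidation (t-BuOOH, catalytic benzyltrimethylammonium hydroxide, THF, −20 °C) anti to the C12 chain would give methyl (10α,11α,13E,15S)-10,11-epoxy-15-hydroxy-9-oxoprost-13-en-5-ynoate F5. Reductive cleavage of the C10–O bond α to the ketone (Zn, NH4Cl, EtOH/H2O) rejoins the route at 15.

Further compounds
F1 | step 4 | 4,4-dimethoxybutanal | COC(OC)CCC=O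
F2 | step 4 | methyl (8R,9R)-9-formyl-11,11-dimethoxy-8-(nitromethyl)undec-5-ynoate | COC(OC)C[C@@H](C=O)[C@H](C[N+](=O)[O-])CC#CCCCC(=O)OC
F3 | step 3 | methyl 8-oxooct-5-ynoate | O=CCC#CCCCC(=O)OC
F4 | step 3 | methyl 8-hydroxy-9-nitronon-5-ynoate (racemic) | OC(C[N+](=O)[O-])CC#CCCCC(=O)OC
F5 | step 8 | methyl (10α,11α,13E,15S)-10,11-epoxy-15-hydroxy-9-oxoprost-13-en-5-ynoate | CCCCC[C@H](O)/C=C/[C@@H]1[C@@H](CC#CCCCC(=O)OC)C(=O)[C@H]2O[C@@H]12
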